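The tetrahydrofuran (O1, C2 bearing the hydroxyphenyl group, C3 bearing C3a, C4 bearing C4a, C5) is cut at O1–C5 and C3–C4. The ring exposes two retrons: O1–C5–C4–C4a(=O) is a β-alkoxy ketone, and C2 and C3a carry oxygen on either side of C3. In one flask the carbinol oxygen of an erythro epoxy alcohol adds to an aryl vinyl ketone and the resulting enolate opens the oxirane at C3, which closes the ring, sets C3 and C4 and frees the C3a oxygen for acetylation. The precursors are (S)-[4-(triisopropylsilyloxy)phenyl][(R)-oxiran-2-yl]methanol and 1-(4-methoxyphenyl)prop-2-en-1-one.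

Key step: step 5

Remark 1: the target is read as (2R,3S,4R) in the ring (2,3-trans, 3,4-trans) with (S) at C4a; C2 keeps the carbinol configuration of 5 and C3 comes from the (R)-oxirane carbon by one inversion, so the (S,R)-erythro epoxy alcohol is the correct isomer and no structure needed correction.

Remark 2: the phenol is carried as its triisopropylsilyl ether because a smaller silyl group could be transferred to the lithium alkoxide formed in step 5; enone 7 is made fresh, and the base in step 5 is held near one equivalent.

Step 1
Reactants: 1 4-hydroxybenzaldehyde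
Product: 2 4-(triisopropylsilyloxy)benzaldehyde
Conditions: iPr3SiCl (1.1 equiv), imidazole (2.2 equiv), DMF, 0 °C to rt
Reagents that add atoms: chlorotriisopropylsilane, CC(C)[Si](Cl)(C(C)C)C(C)C
Why: Silyl ether formation on a phenol with a silyl chloride and imidazole is routine, and the bulky triisopropylsilyl group should resist the Grignard reagent, lithium amide and lithium alkoxide ahead yet fall to fluoride.

Step 2
Reactants: 2 4-(triisopropylsilyloxy)benzaldehyde; 3 vinylmagnesium bromide
Product: 4 racemic 1-[4-(triisopropylsilyloxy)phenyl]prop-2-en-1-ol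
Conditions: THF, −78 to 0 °C; sat. aq NH4Cl
Reagents that add atoms: none
Why: Grignard 1,2-addition of a vinyl nucleophile to an aromatic aldehyde gives the allylic alcohol, whose carbinol centre is formed without control and is resolved in step 3.

Step 3
Reactants: 4 racemic 1-[4-(triisopropylsilyloxy)phenyl]prop-2-en-1-ol
Product: 5 (S)-[4-(triisopropylsilyloxy)phenyl][(R)-oxiran-2-yl]methanol
Conditions: Ti(OiPr)4 (10 mol %), L-(+)-diisopropyl tartrate (15 mol %), tBuOOH (0.45 equiv, anhydrous in isooctane), 4 Å molecular sieves, CH2Cl2, −20 °C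
Reagents that add atoms: tert-butyl hydroperoxide, CC(C)(C)OO
Why: Sharpless asymmetric epoxidation run as a kinetic resolution: with the (2R,3R)-tartrate the (R)-alcohol should be epoxidised much faster than its mirror image, on the alkene face that places the new (R)-oxirane carbon erythro to the carbinol, so that stopping below half conversion should give 5 in high enantiomeric and diastereomeric purity while the unreacted (S)-alcohol is removed by chromatography.

Step 4
Reactants: 6 3-chloro-1-(4-methoxyphenyl)propan-1-one
Product: 7 1-(4-methoxyphenyl)prop-2-en-1-one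
Conditions: Et3N (1.5 equiv), CH2Cl2, 0 °C to rt; used at once
Reagents that add atoms: none
Why: Base-induced E1cB loss of HCl from a β-chloro ketone gives the aryl vinyl ketone, which is prepared immediately before use because it polymerises on storage.

Step 5
Reactants: 5 (S)-[4-(triisopropylsilyloxy)phenyl][(R)-oxiran-2-yl]methanol; 7 1-(4-methoxyphenyl)prop-2-en-1-one
Product: 11 [(2R,3S,4R)-4-(4-methoxybenzoyl)-2-[4-(triisopropylsilyloxy)phenyl]tetrahydrofuran-3-yl]methyl acetate, via oxa-Michael adduct 8 (not isolated), via lithium enolate 9 (not isolated), via lithium alkoxide 10 (not isolated)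
Conditions: 7 (1.1 equiv, slow addition), PMe3 (10 mol %), THF, 0 °C to rt; then LiN(SiMe3)2 (1.1 equiv), −78 to 0 °C; then Ac2O (2 equiv), 0 °C
Reagents that add atoms: acetic anhydride, CC(=O)OC(C)=O
Why: Proposed new method: PMe3 adds to enone 7 and the phosphonium enolate so formed deprotonates carbinol 5, whose alkoxide adds to a second molecule of 7 to give ether 8 (bond O1–C5); LiN(SiMe3)2 then converts 8 into the Z-lithium enolate 9, its carbon C4 displaces the oxirane oxygen at C3 from the rear (bond C3–C4), and the primary alkoxide 10 released at C3a is acetylated by Ac2O. The closest known reaction types are the phosphine-catalysed addition of alcohols to vinyl ketones and the intramolecular opening of epoxides by enolates and nitrile anions (Stork epoxynitrile cyclisation), which have not been run in sequence in one flask on a β-alkoxy ketone. The tetrahydrofuran closes in the 5-exo-tet mode. C3 is fixed by stereospecific inversion at the (R)-oxirane carbon, which turns the erythro relationship of 5 into the 2,3-trans ring while C2 is untouched, and C4 is fixed by the enolate approaching with its aroyl-bearing end turned away from the C3a arm, a trans arrangement that is also the more stable one and can be reached by enolisation. The step needs attack at the inner carbon C3 instead of C3a and no scrambling of the epoxy alcohol: the three-atom tether C5–O1–C2 allows a collinear rear-side approach only to C3, the carbinol oxygen is already an ether when strong base arrives so that Payne rearrangement is blocked, loss of the alkoxide from 9 merely returns 5 and 7 whereas ring closure is irreversible, and about one equivalent of base plus immediate acetylation should keep the ketone from being enolised or attacked by the C3a alkoxide.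

Step 6
Reactants: 11 [(2R,3S,4R)-4-(4-methoxybenzoyl)-2-[4-(triisopropylsilyloxy)phenyl]tetrahydrofuran-3-yl]methyl acetate
Product: 12 [(2R,3S,4R)-4-[(S)-hydroxy(4-methoxyphenyl)methyl]-2-[4-(triisopropylsilyloxy)phenyl]tetrahydrofuran-3-yl]methyl acetate
Conditions: LiBH(sBu)3 (L-Selectride, 1.2 equiv), THF, −78 °C; AcOH quench
Reagents that add atoms: none
Why: Substrate-controlled hydride reduction of an α-branched aryl ketone (Felkin–Anh model): with the more substituted ring carbon C3 perpendicular to the carbonyl group and the bulky borohydride entering anti to it past the C4 hydrogen, the (S)-carbinol at C4a should dominate, the same face being predicted if lithium bridges the carbonyl oxygen and O1, while the acetate and the aryl silyl ether should not be attacked at −78 °C.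

Step 7
Reactants: 12 [(2R,3S,4R)-4-[(S)-hydroxy(4-methoxyphenyl)methyl]-2-[4-(triisopropylsilyloxy)phenyl]tetrahydrofuran-3-yl]methyl acetate
Product: 13 [(2R,3S,4R)-4-[(S)-acetoxy(4-methoxyphenyl)methyl]-2-[4-(triisopropylsilyloxy)phenyl]tetrahydrofuran-3-yl]methyl acetate
Conditions: Ac2O (2 equiv), pyridine, 4-(dimethylamino)pyridine (5 mol %), CH2Cl2, 0 °C to rt
Reagents that add atoms: acetic anhydride, CC(=O)OC(C)=O
Why: Nucleophile-catalysed acetylation of a secondary alcohol with acetic anhydride touches no stereocentre, and any acetyl transfer between the C4a and C3a oxygens during step 6 is of no consequence because both end as acetates.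

Step 8
Reactants: 13 [(2R,3S,4R)-4-[(S)-acetoxy(4-methoxyphenyl)methyl]-2-[4-(triisopropylsilyloxy)phenyl]tetrahydrofuran-3-yl]methyl acetate
Product: 14 [(2R,3S,4R)-4-[(S)-acetoxy(4-methoxyphenyl)methyl]-2-(4-hydroxyphenyl)tetrahydrofuran-3-yl]methyl acetate
Conditions: Bu4NF (1.2 equiv), AcOH (1.5 equiv), THF, 0 °C
Reagents that add atoms: none
Why: Fluoride cleavage of an aryl silyl ether is much faster than attack on alkyl acetates, and the acetic acid buffer protonates the phenoxide as it forms, so that neither acyl transfer nor opening of the para-hydroxybenzylic C2–O1 bond through a quinone methide should occur.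

Compound list

1 | 4-hydroxybenzaldehyde | O=Cc1ccc(O)cc1 | starting material
2 | 4-(triisopropylsilyloxy)benzaldehyde | CC(C)[Si](Oc1ccc(C=O)cc1)(C(C)C)C(C)C | intermediate
3 | vinylmagnesium bromide | C=C[Mg]Br | starting material
4 | racemic 1-[4-(triisopropylsilyloxy)phenyl]prop-2-en-1-ol | C=CC(O)c1ccc(O[Si](C(C)C)(C(C)C)C(C)C)cc1 | intermediate
5 | (S)-[4-(triisopropylsilyloxy)phenyl][(R)-oxiran-2-yl]methanol (erythro) | O[C@@H](c1ccc(O[Si](C(C)C)(C(C)C)C(C)C)cc1)[C@H]1CO1 | intermediate
6 | 3-chloro-1-(4-methoxyphenyl)propan-1-one | COc1ccc(C(=O)CCCl)cc1 | starting material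
7 | 1-(4-methoxyphenyl)prop-2-en-1-one | COc1ccc(C(=O)C=C)cc1 | intermediate
8 | 1-(4-methoxyphenyl)-3-{(S)-[(R)-oxiran-2-yl][4-(triisopropylsilyloxy)phenyl]methoxy}propan-1-one (oxa-Michael adduct) | COc1ccc(C(=O)CCO[C@@H](c2ccc(O[Si](C(C)C)(C(C)C)C(C)C)cc2)[C@H]2CO2)cc1 | intermediate
9 | lithium (Z)-1-(4-methoxyphenyl)-3-{(S)-[(R)-oxiran-2-yl][4-(triisopropylsilyloxy)phenyl]methoxy}prop-1-en-1-olate (lithium enolate) | [Li+].COc1ccc(/C([O-])=C/CO[C@@H](c2ccc(O[Si](C(C)C)(C(C)C)C(C)C)cc2)[C@H]2CO2)cc1 | intermediate
10 | lithium [(2R,3S,4R)-4-(4-methoxybenzoyl)-2-[4-(triisopropylsilyloxy)phenyl]tetrahydrofuran-3-yl]methanolate (lithium alkoxide) | [Li+].COc1ccc(C(=O)[C@H]2CO[C@@H](c3ccc(O[Si](C(C)C)(C(C)C)C(C)C)cc3)[C@@H]2C[O-])cc1 | intermediate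
11 | [(2R,3S,4R)-4-(4-methoxybenzoyl)-2-[4-(triisopropylsilyloxy)phenyl]tetrahydrofuran-3-yl]methyl acetate | COc1ccc(C(=O)[C@H]2CO[C@@H](c3ccc(O[Si](C(C)C)(C(C)C)C(C)C)cc3)[C@@H]2COC(C)=O)cc1 | intermediate
12 | [(2R,3S,4R)-4-[(S)-hydroxy(4-methoxyphenyl)methyl]-2-[4-(triisopropylsilyloxy)phenyl]tetrahydrofuran-3-yl]methyl acetate | COc1ccc([C@@H](O)[C@H]2CO[C@@H](c3ccc(O[Si](C(C)C)(C(C)C)C(C)C)cc3)[C@@H]2COC(C)=O)cc1 | intermediate
13 | [(2R,3S,4R)-4-[(S)-acetoxy(4-methoxyphenyl)methyl]-2-[4-(triisopropylsilyloxy)phenyl]tetrahydrofuran-3-yl]methyl acetate | COc1ccc([C@@H](OC(C)=O)[C@H]2CO[C@@H](c3ccc(O[Si](C(C)C)(C(C)C)C(C)C)cc3)[C@@H]2COC(C)=O)cc1 | intermediate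
14 | [(2R,3S,4R)-4-[(S)-acetoxy(4-methoxyphenyl)methyl]-2-(4-hydroxyphenyl)tetrahydrofuran-3-yl]methyl acetate | COc1ccc([C@@H](OC(C)=O)[C@H]2CO[C@@H](c3ccc(O)cc3)[C@@H]2COC(C)=O)cc1 | target

Total step count: 8. Longest linear sequence: 7 steps (1, 2, 3, 5, 6, 7, 8); step 4 is a one-step branch.

Steps most likely to fail

Step 5. The enolate may shed the alkoxide, or the enone may oligomerise under the phosphine, faster than the oxirane is opened; attack at C3a or enolisation of the product before acetylation would also erode the outcome. The fallback uses known chemistry, sets out from 5 and returns at 11.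
- The carbinol of 5 is added to acrylonitrile under PMe3 catalysis to give the cyanoethyl ether 3-{(S)-[(R)-oxiran-2-yl][4-(triisopropylsilyloxy)phenyl]methoxy}propanenitrile F1.
- A Stork epoxynitrile cyclisation (KN(SiMe3)2, THF, −78 to 0 °C) follows, in which the much more nucleophilic nitrile anion opens the oxirane at C3 in the same 5-exo sense. Silylation of the alkoxide in the flask with Et3SiCl then gives (2R,3S,4S)-3-[(triethylsilyloxy)methyl]-2-[4-(triisopropylsilyloxy)phenyl]tetrahydrofuran-4-carbonitrile F2.
- Addition of 4-MeOC6H4MgBr to the nitrile and hydrolysis of the imine with dilute HCl, which also removes the triethylsilyl group, gives the hydroxy ketone [(2R,3S,4R)-3-(hydroxymethyl)-2-[4-(triisopropylsilyloxy)phenyl]tetrahydrofuran-4-yl](4-methoxyphenyl)methanone F3.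
- Acetylation (Ac2O, pyridine) gives 11; a short treatment with DBU should bring any C4 epimer to the trans ketone.

Step 6. Facial discrimination in the hydride delivery may be poor, because the two ring carbons flanking C4 differ only moderately in size. The fallback sets out from 11 and returns at 12, and replaces substrate control by catalyst control. It is a Corey–Bakshi–Shibata reduction with BH3·SMe2 and (R)-1-methyl-3,3-diphenyltetrahydro-1H,3H-pyrrolo[1,2-c][1,3,2]oxazaborole (toluene/THF, −20 °C). This catalyst should deliver hydride to the face that gives the (S)-aryl carbinol whatever the bias of C4; new compounds: none F0.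

Step 3. Discrimination between the enantiomers of a terminal vinyl carbinol may be incomplete when the product is harvested, and the electron-rich benzylic epoxy alcohol may degrade during a long exposure to the titanium alkoxide. The fallback sets out from 4 and returns at 5, and separates resolution from epoxidation.
- A lipase-catalysed acylation (lipase B from Candida antarctica, vinyl acetate, hexane, rt) should acetylate the (R)-alcohol selectively (aryl as the large group, vinyl as the medium one) to give (R)-1-[4-(triisopropylsilyloxy)phenyl]prop-2-en-1-yl acetate F4.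
- F4 is separated from the (S)-alcohol and cleaved with iBu2AlH (CH2Cl2, −78 °C) to (R)-1-[4-(triisopropylsilyloxy)phenyl]prop-2-en-1-ol F5.
- This single enantiomer is epoxidised to full conversion under Sharpless conditions with the (2R,3R)-tartrate, where reagent and substrate preferences reinforce each other, to give 5.

Further compounds
F1 | step 5 | 3-{(S)-[(R)-oxiran-2-yl][4-(triisopropylsilyloxy)phenyl]methoxy}propanenitrile | N#CCCO[C@@H](c1ccc(O[Si](C(C)C)(C(C)C)C(C)C)cc1)[C@H]1CO1
F2 | step 5 | (2R,3S,4S)-3-[(triethylsilyloxy)methyl]-2-[4-(triisopropylsilyloxy)phenyl]tetrahydrofuran-4-carbonitrile | N#C[C@H]1CO[C@@H](c2ccc(O[Si](C(C)C)(C(C)C)C(C)C)cc2)[C@@H]1CO[Si](CC)(CC)CC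
F3 | step 5 | [(2R,3S,4R)-3-(hydroxymethyl)-2-[4-(triisopropylsilyloxy)phenyl]tetrahydrofuran-4-yl](4-methoxyphenyl)methanone | COc1ccc(C(=O)[C@H]2CO[C@@H](c3ccc(O[Si](C(C)C)(C(C)C)C(C)C)cc3)[C@@H]2CO)cc1
F0 | step 6 | none | none
F4 | step 3 | (R)-1-[4-(triisopropylsilyloxy)phenyl]prop-2-en-1-yl acetate | C=C[C@@H](OC(C)=O)c1ccc(O[Si](C(C)C)(C(C)C)C(C)C)cc1
F5 | step 3 | (R)-1-[4-(triisopropylsilyloxy)phenyl]prop-2-en-1-ol | C=C[C@@H](O)c1ccc(O[Si](C(C)C)(C(C)C)C(C)C)cc1
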